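**Strategy.** The ten-membered carbocycle (ring A, C1–C10) is cut at C2–C3, the one ring bond whose carbons are both allylic methylenes, set between the Z alkenes C1=C10 and C4=C5. In one operation the potassium carbanion of a C3 allylic phenyl sulfone displaces a primary allylic bromide at C2; this forges C2–C3 and closes ring A, the two cis alkenes acting as turns that bring the chain ends together. The precursor is an open C2-bromo, C3-sulfonyl chain that already carries the C6–C9 stereotetrad, both Z alkenes and the lactone (ring B) masked as C6/C12 silyl ethers. Desulfonylation, lactonisation and the two esterifications follow.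

Key step: step 20

Remarks on the chemistry:
- Germacrane numbering is used throughout: ring A = C1–C10; ring B = lactone O–C6–C7–C11–C12; C13 = exocyclic methylene; C14 on C10; C15 on C4. PMB = 4-methoxybenzyl, Piv = pivaloyl.
- Acetals 19, 20, 22 and 23 are taken as mixtures at the acetal carbon and sulfone 33 as a mixture at C3; both centres disappear later (steps 14 and 21).
- The C12 hydroxyl is carried as a TBDPS ether so that the C9 TES ether can be cleaved alone in step 22.
- The sulfone is cleaved by palladium/hydride because a free allyl anion spanning C3–C5 would have the C6 silyloxy group in the β position.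

**Route**

Step 1
Reactants: 1 but-2-yne-1,4-diol
Product: 2 4-[(4-methoxybenzyl)oxy]but-2-yn-1-ol
Conditions: NaH (1 equiv), 4-methoxybenzyl chloride (1 equiv), Bu4NI (cat.), 1 in threefold excess, THF/DMF, 0 °C to rt
Reagents that add atoms: 4-methoxybenzyl chloride, COc1ccc(CCl)cc1
Why: Williamson ether synthesis on the monoalkoxide, the excess of the symmetrical diol holding back the bis-ether.

Step 2
Reactants: 2 4-[(4-methoxybenzyl)oxy]but-2-yn-1-ol
Product: 4 (Z)-3-iodo-4-[(4-methoxybenzyl)oxy]but-2-en-1-ol, via alkenylaluminate 3 (not isolated)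
Conditions: NaAlH2(OCH2CH2OMe)2 (1.5 equiv), THF, 0 °C; then I2, THF, −78 °C to 0 °C
Reagents that add atoms: iodine, II
Why: Hydroxyl-directed trans-hydroalumination of the propargylic alcohol puts aluminium on the distal alkyne carbon (five-membered O–Al–C chelate 3), and iodinolysis with retention gives the Z iodoalkene in which iodine (the later C9 position) is cis to C2.

Step 3
Reactants: 4 (Z)-3-iodo-4-[(4-methoxybenzyl)oxy]but-2-en-1-ol
Product: 5 (Z)-3-iodo-4-[(4-methoxybenzyl)oxy]but-2-en-1-yl pivalate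
Conditions: PivCl, pyridine, DMAP (cat.), CH2Cl2, 0 °C
Reagents that add atoms: pivaloyl chloride, CC(C)(C)C(Cl)=O
Why: Simple acylation of the primary alcohol, the pivalate being inert to the later chromium-mediated coupling and removable by hydride.

Step 4
Reactants: 6 prop-2-yn-1-ol
Product: 8 (Z)-3-iodo-2-methylprop-2-en-1-ol, via alkenylmagnesium alkoxide 7 (not isolated)
Conditions: MeMgBr (2.3 equiv), CuI (10 mol%), THF, −10 °C to rt; then I2, −10 °C
Reagents that add atoms: methylmagnesium bromide, C[Mg]Br; iodine, II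
Why: Copper-catalysed anti-carbomagnesiation of the propargylic alkoxide delivers methyl to C2 and magnesium to C3 inside a chelate, so iodinolysis gives only the Z iodide (the C3–C5 unit with C15).

Step 5
Reactants: 8 (Z)-3-iodo-2-methylprop-2-en-1-ol
Product: 10 (Z)-[(3-iodo-2-methylprop-2-en-1-yl)sulfonyl]benzene, via allylic mesylate 9 (not isolated)
Conditions: MsCl, Et3N, THF, −20 °C; then PhSO2Na, DMF, rt
Reagents that add atoms: sodium benzenesulfinate, [Na+].[O-]S(=O)c1ccccc1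
Why: Mesylation followed by SN2 S-alkylation of the sulfinate at the primary allylic carbon gives the sulfone without touching the Z iodoalkene, so C3 never needs a protecting group.

Step 6
Reactants: 11 2-bromoprop-2-en-1-ol
Product: 12 [(2-bromoprop-2-en-1-yl)oxy](tert-butyl)diphenylsilane
Conditions: TBDPSCl, imidazole, CH2Cl2, rt
Reagents that add atoms: tert-butyl(chloro)diphenylsilane, CC(C)(C)[Si](Cl)(c1ccccc1)c1ccccc1
Why: Standard silylation of a primary alcohol, giving the robust C12 ether.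

Step 7
Reactants: 2 4-[(4-methoxybenzyl)oxy]but-2-yn-1-ol
Product: 14 (E)-4-[(4-methoxybenzyl)oxy]but-2-en-1-ol, via lithium alkenylalanate 13 (not isolated)
Conditions: LiAlH4 (1.5 equiv), THF, 0 °C to rt; then aq. potassium sodium tartrate
Reagents that add atoms: none
Why: Hydroxyl-directed trans-hydroalumination of the propargylic alcohol by LiAlH4, in which the alkoxyaluminium hydride delivers hydride to the proximal alkyne carbon and closes the cyclic alanate 13, followed by protonolysis of the C–Al bond with retention gives the E allylic alcohol.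

Step 8
Reactants: 14 (E)-4-[(4-methoxybenzyl)oxy]but-2-en-1-ol
Product: 15 [(2R,3R)-3-{[(4-methoxybenzyl)oxy]methyl}oxiran-2-yl]methanol
Conditions: Ti(OiPr)4 (10 mol%), D-(−)-diethyl tartrate (12 mol%), t-BuOOH, 4 Å MS, CH2Cl2, −20 °C
Reagents that add atoms: tert-butyl hydroperoxide, CC(C)(C)OO
Why: Sharpless asymmetric epoxidation, in which the D-(−)-tartrate ligand directs oxygen to the face that gives the (2R,3R)-epoxide and so fixes the absolute configuration of C7 and C8.

Step 9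
Reactants: 12 [(2-bromoprop-2-en-1-yl)oxy](tert-butyl)diphenylsilane; 15 [(2R,3R)-3-{[(4-methoxybenzyl)oxy]methyl}oxiran-2-yl]methanol
Product: 18 (2S,3S)-2-{3-[(tert-butyldiphenylsilyl)oxy]prop-1-en-2-yl}-4-[(4-methoxybenzyl)oxy]butane-1,3-diol, via alkenyllithium 16 (not isolated), via alkenylmagnesium bromide 17 (not isolated)
Conditions: 12 (3 equiv), t-BuLi (6 equiv), Et2O, −78 °C; MgBr2·OEt2, −78 °C to −40 °C; then CuI (15 mol%), 15, THF, −40 °C to −20 °C
Reagents that add atoms: none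
Why: Copper-catalysed Grignard opening of a 2,3-epoxy alcohol with a C4 alkoxy group occurs at C2 (here C7) with inversion, which attaches the C11–C13 unit and sets C7 anti to the C8 hydroxyl.

Step 10
Reactants: 18 (2S,3S)-2-{3-[(tert-butyldiphenylsilyl)oxy]prop-1-en-2-yl}-4-[(4-methoxybenzyl)oxy]butane-1,3-diol
Product: 19 (2S)-3-{[(tert-butyldiphenylsilyl)oxy]methyl}-2-[(4S)-2-(4-methoxyphenyl)-1,3-dioxolan-4-yl]but-3-en-1-ol
Conditions: DDQ (1.1 equiv), 4 Å MS, dry CH2Cl2, −10 °C to 0 °C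
Reagents that add atoms: none
Why: Oxidative acetalisation: DDQ turns the PMB ether into an oxocarbenium ion that the neighbouring C8 hydroxyl traps as a five-membered acetal, so O8 and O9 are protected together and the primary C6 hydroxyl stays free.

Step 11
Reactants: 19 (2S)-3-{[(tert-butyldiphenylsilyl)oxy]methyl}-2-[(4S)-2-(4-methoxyphenyl)-1,3-dioxolan-4-yl]but-3-en-1-ol
Product: 20 (2R)-3-{[(tert-butyldiphenylsilyl)oxy]methyl}-2-[(4S)-2-(4-methoxyphenyl)-1,3-dioxolan-4-yl]but-3-enal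
Conditions: Dess–Martin periodinane, NaHCO3, CH2Cl2, 0 °C; used crude
Reagents that add atoms: none
Why: Dess–Martin oxidation under buffered, non-basic conditions, chosen so that the β,γ-unsaturated aldehyde neither epimerises at C7 nor moves into conjugation.

Step 12
Reactants: 20 (2R)-3-{[(tert-butyldiphenylsilyl)oxy]methyl}-2-[(4S)-2-(4-methoxyphenyl)-1,3-dioxolan-4-yl]but-3-enal; 10 (Z)-[(3-iodo-2-methylprop-2-en-1-yl)sulfonyl]benzene
Product: 22 (2Z,4R,5S)-6-{[(tert-butyldiphenylsilyl)oxy]methyl}-5-[(4S)-2-(4-methoxyphenyl)-1,3-dioxolan-4-yl]-2-methyl-1-(phenylsulfonyl)hepta-2,6-dien-4-ol, via alkenylchromium dichloride 21 (not isolated)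
Conditions: 10 (1.8 equiv), CrCl2 (5 equiv), NiCl2 (1 mol%), degassed DMSO, rt
Reagents that add atoms: none
Why: Nozaki–Hiyama–Kishi coupling, in which the non-basic alkenylchromium reagent 21 tolerates the sulfone and the enolisable aldehyde and keeps the Z geometry, while Felkin–Anh attack anti to the dioxolanyl group (also 1,3-anti to O8) should set C6 as R.

Step 13
Reactants: 22 C6 allylic alcohol (6R,7S,8S)
Product: 23 C6 tert-butyldimethylsilyl ether of 22 (6R,7R,8S)
Conditions: TBSOTf, 2,6-lutidine, CH2Cl2, −78 °C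
Reagents that add atoms: tert-butyldimethylsilyl triflate, CC(C)(C)[Si](C)(C)OS(=O)(=O)C(F)(F)F
Why: Silylation of the hindered secondary allylic alcohol with the silyl triflate, run cold and briefly so that the acetal is not touched.

Step 14
Reactants: 23 C6 TBS ether with C8/C9 4-methoxybenzylidene acetal
Product: 24 open C3–C9 chain with C9 primary alcohol, C8 O-PMB, C6 O-TBS, C12 O-TBDPS and C3 phenylsulfonyl (6R,7R,8S)
Conditions: iBu2AlH (3 equiv), CH2Cl2, −78 °C to 0 °C; aq. potassium sodium tartrate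
Reagents that add atoms: none
Why: Reductive opening of the 4-methoxybenzylidene acetal, in which aluminium binds the less hindered primary oxygen so that hydride leaves the PMB group on O8 and frees the C9 hydroxyl.

Step 15
Reactants: 24 C9 primary alcohol
Product: 25 C9 aldehyde of 24 (6R,7R,8S)
Conditions: Dess–Martin periodinane, NaHCO3, CH2Cl2, 0 °C; used crude
Reagents that add atoms: none
Why: Dess–Martin oxidation of a primary alcohol under buffered conditions that keep the α-alkoxy centre C8 intact.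

Step 16
Reactants: 25 C9 aldehyde; 5 (Z)-3-iodo-4-[(4-methoxybenzyl)oxy]but-2-en-1-yl pivalate
Product: 27 open-chain C9 alcohol with C2 O-pivaloyl and C14 O-PMB on the Z-C1=C10 alkene (6R,7R,8S,9R), via alkenylchromium dichloride 26 (not isolated)
Conditions: 5 (2 equiv), CrCl2 (6 equiv), NiCl2 (1 mol%), degassed DMSO, rt
Reagents that add atoms: none
Why: Nozaki–Hiyama–Kishi coupling with retention of the Z iodoalkene geometry, in which Felkin–Anh attack anti to the α-OPMB group in the non-chelating medium should give the 8,9-anti alcohol (C9 R), the minor epimer being removed by chromatography.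

Step 17
Reactants: 27 open-chain C9 alcohol
Product: 28 C9 triethylsilyl ether of 27
Conditions: TESOTf, 2,6-lutidine, CH2Cl2, −78 °C
Reagents that add atoms: triethylsilyl triflate, CC[Si](CC)(CC)OS(=O)(=O)C(F)(F)F
Why: Silylation of the secondary allylic alcohol with a group that can later be removed in the presence of TBS and TBDPS ethers.

Step 18
Reactants: 28 C9 TES ether with C2 pivalate
Product: 29 C2 allylic alcohol (6R,7R,8S,9R)
Conditions: iBu2AlH (2.5 equiv), CH2Cl2, −78 °C; aq. potassium sodium tartrate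
Reagents that add atoms: none
Why: Hydride cleavage of the pivalate ester at low temperature, to which silyl ethers, PMB ethers and the sulfone are inert.

Step 19
Reactants: 29 C2 allylic alcohol
Product: 31 seco bromo sulfone: C2 allylic bromide, Z-C1=C10 with C14 O-PMB, C9 O-TES, C8 O-PMB, C7 3-(TBDPS-oxy)prop-1-en-2-yl, C6 O-TBS, Z-C4=C5, C3 phenylsulfonyl (6R,7R,8S,9R), via allylic mesylate 30 (not isolated)
Conditions: MsCl, Et3N, THF, −40 °C; then LiBr, THF, −40 °C to 0 °C; used at once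
Reagents that add atoms: lithium bromide, [Li+].[Br-]
Why: Mesylation and SN2 displacement by bromide at the primary allylic carbon under nearly neutral conditions, which leaves the Z alkene, the TES ether and the acidic sulfone methylene untouched.

Step 20
Reactants: 31 seco bromo sulfone
Product: 33 ten-membered ring A sulfone (C3 phenylsulfonyl, either epimer; 6R,7R,8S,9R), via potassium carbanion 32 (not isolated)
Conditions: 31 in THF (0.002 M), −78 °C; KN(SiMe3)2 (1.15 equiv) by syringe pump over 4 h; −78 °C to −45 °C; aq. NH4Cl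
Reagents that add atoms: none
Why: KN(SiMe3)2 removes a proton from C3, which lies between the sulfonyl group and the C4=C5 alkene, and the α-sulfonyl allyl carbanion 32 displaces bromide from the primary allylic C2 in an intramolecular SN2 reaction that forms C2–C3. The closest known reaction type is macrocyclisation by intramolecular alkylation of sulfur-stabilised allylic carbanions with allylic halides, used for ten- and fourteen-membered terpenoid rings. Ring A closes in the 10-exo-tet mode, helped by the two Z alkenes, which fold the chain so that C2 and C3 lie within reach. The only new stereocentre, C3, is not controlled and need not be, since it becomes a methylene group in step 21. The step needs α- and not γ-alkylation, retention of both Z alkenes and no 1,4-loss of the C6 silanolate; charge localisation next to sulfur, a bromide that can react only by SN2, the poor silyloxy leaving group and −78 °C should secure this. High dilution with slow addition of the base keeps intermolecular alkylation down.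

Step 21
Reactants: 33 ten-membered sulfone
Product: 34 desulfonylated ring A compound (C3 methylene; 6R,7R,8S,9R)
Conditions: LiBHEt3 (3 equiv), PdCl2(dppp) (5 mol%), THF, 0 °C
Reagents that add atoms: none
Why: Palladium-catalysed hydrogenolysis of the allylic sulfone, in which zerovalent palladium ionises the C3–S bond and hydride is delivered to C3, the allyl terminus remote from the C6 silyloxy group, so that position and Z geometry of the C4=C5 alkene are kept and no free allyl anion is formed.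

Step 22
Reactants: 34 desulfonylated macrocycle
Product: 35 C9 alcohol (C6 O-TBS, C12 O-TBDPS, C8 and C14 O-PMB retained)
Conditions: PPTS (cat.), MeOH/CH2Cl2 (1:1), 0 °C
Reagents that add atoms: none
Why: Acid-catalysed methanolysis cleaves the secondary TES ether far faster than the secondary TBS and the primary TBDPS ether.

Step 23
Reactants: 35 C9 alcohol
Product: 36 C9 acetate
Conditions: Ac2O, DMAP (cat.), pyridine, CH2Cl2, 0 °C to rt
Reagents that add atoms: acetic anhydride, CC(=O)OC(C)=O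
Why: DMAP-catalysed acetylation of the only free hydroxyl group.

Step 24
Reactants: 36 C9 acetate
Product: 37 C6,C12-diol (6R,7S,8S,9R)
Conditions: HF·pyridine, pyridine, THF, 0 °C to rt
Reagents that add atoms: none
Why: Buffered fluoride cleavage of the TBS and TBDPS ethers, which leaves the acetate and both PMB ethers in place.

Step 25
Reactants: 37 C6,C12-diol
Product: 40 12,6-lactone (ring B) with C8 and C14 O-PMB and C9 acetate, via enal 38 (not isolated), via lactol 39 (not isolated)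
Conditions: TEMPO (20 mol%), PhI(OAc)2 (2.5 equiv), CH2Cl2, rt
Reagents that add atoms: none
Why: Oxidative lactonisation with TEMPO/PhI(OAc)2, which oxidises the primary allylic C12 alcohol to enal 38, lets the C6 hydroxyl close lactol 39 (5-exo-trig) and oxidises this to the α-methylene γ-lactone, the trans fusion having been fixed at C6/C7 earlier.

Step 26
Reactants: 40 lactone bis-PMB ether
Product: 41 C8,C14-diol (6R,7R,8S,9R)
Conditions: DDQ (2.5 equiv), CH2Cl2/pH 7 phosphate buffer (10:1), 0 °C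
Reagents that add atoms: none
Why: Oxidative cleavage of both PMB ethers by DDQ in buffered wet dichloromethane, neutral conditions under which neither the acetate nor the lactone migrates.

Step 27
Reactants: 41 C8,C14-diol
Product: 42 target, (6R,7R,8S,9R)-9-acetoxy-8-hydroxy-14-(3-methylbutanoyloxy)germacra-1(10)Z,4Z,11(13)-trien-12,6-olide
Conditions: isovaleryl chloride (1.1 equiv), 2,4,6-collidine, CH2Cl2, −78 °C to −30 °C
Reagents that add atoms: 3-methylbutanoyl chloride, CC(C)CC(Cl)=O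
Why: Chemoselective acylation of the primary allylic C14 hydroxyl, which is far more accessible than the hindered secondary C8 hydroxyl, a weak base and low temperature preventing acetyl migration from O9.

**Compound list**

1 | but-2-yne-1,4-diol | OCC#CCO | starting material
2 | 4-[(4-methoxybenzyl)oxy]but-2-yn-1-ol | OCC#CCOCc1ccc(OC)cc1 | intermediate
3 | sodium alkenylaluminate, five-membered O–Al–C chelate from 2 | [Na+].COCCO[Al-]1(OCCOC)OCC=C1COCc1ccc(OC)cc1 | intermediate
4 | (Z)-3-iodo-4-[(4-methoxybenzyl)oxy]but-2-en-1-ol | OC/C=C(\I)COCc1ccc(OC)cc1 | intermediate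
5 | (Z)-3-iodo-4-[(4-methoxybenzyl)oxy]but-2-en-1-yl pivalate | CC(C)(C)C(=O)OC/C=C(\I)COCc1ccc(OC)cc1 | intermediate
6 | prop-2-yn-1-ol | C#CCO | starting material
7 | (Z)-[3-(bromomagnesiooxy)-2-methylprop-1-en-1-yl]magnesium bromide | Br[Mg]OC/C(C)=C\[Mg]Br | intermediate
8 | (Z)-3-iodo-2-methylprop-2-en-1-ol | OC/C(C)=C\I | intermediate
9 | (Z)-3-iodo-2-methylprop-2-en-1-yl methanesulfonate | CS(=O)(=O)OC/C(C)=C\I | intermediate
10 | (Z)-[(3-iodo-2-methylprop-2-en-1-yl)sulfonyl]benzene | O=S(=O)(C/C(C)=C\I)c1ccccc1 | intermediate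
11 | 2-bromoprop-2-en-1-ol | OCC(Br)=C | starting material
12 | [(2-bromoprop-2-en-1-yl)oxy](tert-butyl)diphenylsilane | C=C(Br)CO[Si](c1ccccc1)(c1ccccc1)C(C)(C)C | intermediate
13 | lithium dihydridoalkenylalanate, five-membered O–Al–C chelate from 2 | [Li+].[AlH2-]1OCC=C1COCc1ccc(OC)cc1 | intermediate
14 | (E)-4-[(4-methoxybenzyl)oxy]but-2-en-1-ol | OC/C=C/COCc1ccc(OC)cc1 | intermediate
15 | [(2R,3R)-3-{[(4-methoxybenzyl)oxy]methyl}oxiran-2-yl]methanol | OC[C@H]1O[C@@H]1COCc1ccc(OC)cc1 | intermediate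
16 | {3-[(tert-butyldiphenylsilyl)oxy]prop-1-en-2-yl}lithium | [Li]C(=C)CO[Si](c1ccccc1)(c1ccccc1)C(C)(C)C | intermediate
17 | {3-[(tert-butyldiphenylsilyl)oxy]prop-1-en-2-yl}magnesium bromide | Br[Mg]C(=C)CO[Si](c1ccccc1)(c1ccccc1)C(C)(C)C | intermediate
18 | (2S,3S)-2-{3-[(tert-butyldiphenylsilyl)oxy]prop-1-en-2-yl}-4-[(4-methoxybenzyl)oxy]butane-1,3-diol (C6–C9 with C11–C13) | COc1ccc(COC[C@@H](O)[C@@H](C(=C)CO[Si](c2ccccc2)(c2ccccc2)C(C)(C)C)CO)cc1 | intermediate
19 | (2S)-3-{[(tert-butyldiphenylsilyl)oxy]methyl}-2-[(4S)-2-(4-methoxyphenyl)-1,3-dioxolan-4-yl]but-3-en-1-ol (acetal carbon: both epimers) | COc1ccc(cc1)C1OC[C@@H](O1)[C@@H](C(=C)CO[Si](c2ccccc2)(c2ccccc2)C(C)(C)C)CO | intermediate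
20 | (2R)-3-{[(tert-butyldiphenylsilyl)oxy]methyl}-2-[(4S)-2-(4-methoxyphenyl)-1,3-dioxolan-4-yl]but-3-enal | COc1ccc(cc1)C1OC[C@@H](O1)[C@@H](C(=C)CO[Si](c2ccccc2)(c2ccccc2)C(C)(C)C)C=O | intermediate
21 | (Z)-[2-methyl-3-(phenylsulfonyl)prop-1-en-1-yl]chromium dichloride | O=S(=O)(C/C(C)=C\[Cr](Cl)Cl)c1ccccc1 | intermediate
22 | (2Z,4R,5S)-6-{[(tert-butyldiphenylsilyl)oxy]methyl}-5-[(4S)-2-(4-methoxyphenyl)-1,3-dioxolan-4-yl]-2-methyl-1-(phenylsulfonyl)hepta-2,6-dien-4-ol (6R,7S,8S) | COc1ccc(cc1)C1OC[C@@H](O1)[C@@H](C(=C)CO[Si](c2ccccc2)(c2ccccc2)C(C)(C)C)[C@H](O)/C=C(/C)CS(=O)(=O)c1ccccc1 | intermediate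
23 | C6 tert-butyldimethylsilyl ether of 22 (6R,7R,8S) | COc1ccc(cc1)C1OC[C@@H](O1)[C@@H](C(=C)CO[Si](c2ccccc2)(c2ccccc2)C(C)(C)C)[C@H](O[Si](C)(C)C(C)(C)C)/C=C(/C)CS(=O)(=O)c1ccccc1 | intermediate
24 | open C3–C9 chain: C9 primary alcohol, C8 O-PMB, C7 3-(TBDPS-oxy)prop-1-en-2-yl, C6 O-TBS, Z-C4=C5, C3 phenylsulfonyl (6R,7R,8S) | OC[C@@H](OCc1ccc(OC)cc1)[C@@H](C(=C)CO[Si](c1ccccc1)(c1ccccc1)C(C)(C)C)[C@H](O[Si](C)(C)C(C)(C)C)/C=C(/C)CS(=O)(=O)c1ccccc1 | intermediate
25 | C9 aldehyde of 24 (6R,7R,8S) | O=C[C@@H](OCc1ccc(OC)cc1)[C@@H](C(=C)CO[Si](c1ccccc1)(c1ccccc1)C(C)(C)C)[C@H](O[Si](C)(C)C(C)(C)C)/C=C(/C)CS(=O)(=O)c1ccccc1 | intermediate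
26 | (Z)-{1-[(4-methoxybenzyl)oxy]-4-(pivaloyloxy)but-2-en-2-yl}chromium dichloride | CC(C)(C)C(=O)OC/C=C(\[Cr](Cl)Cl)COCc1ccc(OC)cc1 | intermediate
27 | open-chain C9 alcohol: C2 O-Piv, Z-C1=C10, C14 O-PMB, C9 OH, C8 O-PMB, C6 O-TBS, C12 O-TBDPS, C3 phenylsulfonyl (6R,7R,8S,9R) | CC(C)(C)C(=O)OC/C=C(/COCc1ccc(OC)cc1)[C@@H](O)[C@@H](OCc1ccc(OC)cc1)[C@@H](C(=C)CO[Si](c1ccccc1)(c1ccccc1)C(C)(C)C)[C@H](O[Si](C)(C)C(C)(C)C)/C=C(/C)CS(=O)(=O)c1ccccc1 | intermediate
28 | C9 triethylsilyl ether of 27 | CC(C)(C)C(=O)OC/C=C(/COCc1ccc(OC)cc1)[C@@H](O[Si](CC)(CC)CC)[C@@H](OCc1ccc(OC)cc1)[C@@H](C(=C)CO[Si](c1ccccc1)(c1ccccc1)C(C)(C)C)[C@H](O[Si](C)(C)C(C)(C)C)/C=C(/C)CS(=O)(=O)c1ccccc1 | intermediate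
29 | C2 allylic alcohol (28 without the pivaloyl group) | OC/C=C(/COCc1ccc(OC)cc1)[C@@H](O[Si](CC)(CC)CC)[C@@H](OCc1ccc(OC)cc1)[C@@H](C(=C)CO[Si](c1ccccc1)(c1ccccc1)C(C)(C)C)[C@H](O[Si](C)(C)C(C)(C)C)/C=C(/C)CS(=O)(=O)c1ccccc1 | intermediate
30 | C2 methanesulfonate of 29 | CS(=O)(=O)OC/C=C(/COCc1ccc(OC)cc1)[C@@H](O[Si](CC)(CC)CC)[C@@H](OCc1ccc(OC)cc1)[C@@H](C(=C)CO[Si](c1ccccc1)(c1ccccc1)C(C)(C)C)[C@H](O[Si](C)(C)C(C)(C)C)/C=C(/C)CS(=O)(=O)c1ccccc1 | intermediate
31 | seco bromo sulfone: C2 bromide, Z-C1=C10, C14 O-PMB, C9 O-TES, C8 O-PMB, C7 3-(TBDPS-oxy)prop-1-en-2-yl, C6 O-TBS, Z-C4=C5, C3 phenylsulfonyl (6R,7R,8S,9R) | BrC/C=C(/COCc1ccc(OC)cc1)[C@@H](O[Si](CC)(CC)CC)[C@@H](OCc1ccc(OC)cc1)[C@@H](C(=C)CO[Si](c1ccccc1)(c1ccccc1)C(C)(C)C)[C@H](O[Si](C)(C)C(C)(C)C)/C=C(/C)CS(=O)(=O)c1ccccc1 | intermediate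
32 | potassium C3 carbanion of 31 | [K+].BrC/C=C(/COCc1ccc(OC)cc1)[C@@H](O[Si](CC)(CC)CC)[C@@H](OCc1ccc(OC)cc1)[C@@H](C(=C)CO[Si](c1ccccc1)(c1ccccc1)C(C)(C)C)[C@H](O[Si](C)(C)C(C)(C)C)/C=C(/C)[CH-]S(=O)(=O)c1ccccc1 | intermediate
33 | ten-membered ring A sulfone: C3 phenylsulfonyl (both epimers), C6 O-TBS, C8 O-PMB, C9 O-TES, C12 O-TBDPS, C14 O-PMB (6R,7R,8S,9R) | CC(C)(C)[Si](C)(C)O[C@@H]1/C=C(/C)C(S(=O)(=O)c2ccccc2)C/C=C(/COCc2ccc(OC)cc2)[C@@H](O[Si](CC)(CC)CC)[C@@H](OCc2ccc(OC)cc2)[C@H]1C(=C)CO[Si](c2ccccc2)(c2ccccc2)C(C)(C)C | intermediate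
34 | desulfonylated ring A compound (C3 methylene) | CC(C)(C)[Si](C)(C)O[C@@H]1/C=C(/C)CC/C=C(/COCc2ccc(OC)cc2)[C@@H](O[Si](CC)(CC)CC)[C@@H](OCc2ccc(OC)cc2)[C@H]1C(=C)CO[Si](c2ccccc2)(c2ccccc2)C(C)(C)C | intermediate
35 | C9 alcohol (34 without the TES group) | CC(C)(C)[Si](C)(C)O[C@@H]1/C=C(/C)CC/C=C(/COCc2ccc(OC)cc2)[C@@H](O)[C@@H](OCc2ccc(OC)cc2)[C@H]1C(=C)CO[Si](c2ccccc2)(c2ccccc2)C(C)(C)C | intermediate
36 | C9 acetate of 35 | CC(C)(C)[Si](C)(C)O[C@@H]1/C=C(/C)CC/C=C(/COCc2ccc(OC)cc2)[C@@H](OC(C)=O)[C@@H](OCc2ccc(OC)cc2)[C@H]1C(=C)CO[Si](c2ccccc2)(c2ccccc2)C(C)(C)C | intermediate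
37 | C6,C12-diol with C9 acetate, C8 and C14 O-PMB (6R,7S,8S,9R) | O[C@@H]1/C=C(/C)CC/C=C(/COCc2ccc(OC)cc2)[C@@H](OC(C)=O)[C@@H](OCc2ccc(OC)cc2)[C@H]1C(=C)CO | intermediate
38 | C12 enal with free C6 hydroxyl | O[C@@H]1/C=C(/C)CC/C=C(/COCc2ccc(OC)cc2)[C@@H](OC(C)=O)[C@@H](OCc2ccc(OC)cc2)[C@H]1C(=C)C=O | intermediate
39 | C12 lactol (O6–C12 closed, both C12 epimers) | C=C1C(O)O[C@@H]2/C=C(/C)CC/C=C(/COCc3ccc(OC)cc3)[C@@H](OC(C)=O)[C@@H](OCc3ccc(OC)cc3)[C@@H]12 | intermediate
40 | 12,6-lactone with C9 acetate, C8 and C14 O-PMB (6R,7S,8S,9R) | C=C1C(=O)O[C@@H]2/C=C(/C)CC/C=C(/COCc3ccc(OC)cc3)[C@@H](OC(C)=O)[C@@H](OCc3ccc(OC)cc3)[C@@H]12 | intermediate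
41 | 12,6-lactone with C9 acetate and free C8 and C14 hydroxyls (6R,7R,8S,9R) | C=C1C(=O)O[C@@H]2/C=C(/C)CC/C=C(/CO)[C@@H](OC(C)=O)[C@@H](O)[C@@H]12 | intermediate
42 | (6R,7R,8S,9R)-9-acetoxy-8-hydroxy-14-(3-methylbutanoyloxy)germacra-1(10)Z,4Z,11(13)-trien-12,6-olide | C=C1C(=O)O[C@@H]2/C=C(/C)CC/C=C(/COC(=O)CC(C)C)[C@@H](OC(C)=O)[C@@H](O)[C@@H]12 | target

**Step count.** Total: 27 steps. Longest linear sequence: 22 steps (step 1, then steps 7 to 27).

**Steps most likely to fail**

Step 20 (ring closure). Intermolecular alkylation to oligomers may outrun the ten-membered closure, or the allyl anion may lose the C6 silanolate by 1,4-elimination. The fallback makes the C2–C3 bond between two molecules and closes ring A at C9–C10 instead. It sets out from alcohol 24 and iodo alcohol 4. Compound 4 would be converted (CBr4, PPh3, CH2Cl2, 0 °C) into (Z)-1-{[(4-bromo-2-iodobut-2-en-1-yl)oxy]methyl}-4-methoxybenzene F1. The dianion of 24 (n-BuLi, 2.1 equiv, THF, −78 °C) would be alkylated at C3 by F1 to give the open iodo sulfone alcohol F2. Dess–Martin oxidation would give the C9 aldehyde F3. An intramolecular Nozaki–Hiyama–Kishi coupling (CrCl2, NiCl2 cat., DMSO/THF, high dilution) would close ring A to the macrocyclic C9 alcohol F4, with C9 set under control of the ring. Silylation (TESOTf, 2,6-lutidine) comes back to the route at 33.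

Step 21 (desulfonylation). Hydride may be delivered to C5, which moves the alkene to C3=C4, or the Z geometry may be lost through isomerisation of the allylpalladium intermediate. The fallback cleaves the C–S bond of 33 by electron transfer: Na(Hg), Na2HPO4, MeOH/THF, −20 °C, the methanol protonating the allyl anion as it forms. It sets out from 33 and comes back at 34 without any new compound (F0).

Step 12 (C5–C6 coupling). Facial selectivity in the addition to the α-branched aldehyde may be poor. The fallback recycles the unwanted alcohol by inversion at oxygen. It sets out from aldehyde 20, whose coupling with 10 gives the C6 epimer of 22 F5 beside 22. A Mitsunobu reaction on F5 (4-nitrobenzoic acid, PPh3, DIAD, toluene, 0 °C) would give the inverted 4-nitrobenzoate of 22 F6, and methanolysis (K2CO3, MeOH, 0 °C) comes back to the route at 22.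

**Further compounds**

F1 | step 20 | (Z)-1-{[(4-bromo-2-iodobut-2-en-1-yl)oxy]methyl}-4-methoxybenzene | BrC/C=C(\I)COCc1ccc(OC)cc1
F2 | step 20 | open iodo sulfone alcohol: 24 alkylated at C3 with the C2–C1=C10(I)–C14 unit (C3 both epimers) | OC[C@@H](OCc1ccc(OC)cc1)[C@@H](C(=C)CO[Si](c1ccccc1)(c1ccccc1)C(C)(C)C)[C@H](O[Si](C)(C)C(C)(C)C)/C=C(/C)C(C/C=C(\I)COCc1ccc(OC)cc1)S(=O)(=O)c1ccccc1
F3 | step 20 | C9 aldehyde of F2 | O=C[C@@H](OCc1ccc(OC)cc1)[C@@H](C(=C)CO[Si](c1ccccc1)(c1ccccc1)C(C)(C)C)[C@H](O[Si](C)(C)C(C)(C)C)/C=C(/C)C(C/C=C(\I)COCc1ccc(OC)cc1)S(=O)(=O)c1ccccc1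
F4 | step 20 | macrocyclic C9 alcohol (33 without the TES group) | CC(C)(C)[Si](C)(C)O[C@@H]1/C=C(/C)C(S(=O)(=O)c2ccccc2)C/C=C(/COCc2ccc(OC)cc2)[C@@H](O)[C@@H](OCc2ccc(OC)cc2)[C@H]1C(=C)CO[Si](c2ccccc2)(c2ccccc2)C(C)(C)C
F0 | step 21 | none | none
F5 | step 12 | C6 epimer of 22 (6S,7S,8S) | COc1ccc(cc1)C1OC[C@@H](O1)[C@@H](C(=C)CO[Si](c2ccccc2)(c2ccccc2)C(C)(C)C)[C@@H](O)/C=C(/C)CS(=O)(=O)c1ccccc1
F6 | step 12 | 4-nitrobenzoate of 22 (C6 configuration as in 22) | COc1ccc(cc1)C1OC[C@@H](O1)[C@@H](C(=C)CO[Si](c2ccccc2)(c2ccccc2)C(C)(C)C)[C@H](OC(=O)c1ccc(cc1)[N+](=O)[O-])/C=C(/C)CS(=O)(=O)c1ccccc1
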